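## Structural features

The target is a diaryl ether. Ring A is a benzene-1,2-diol (C1–OH, C2–OH) whose C3 oxygen bridges to C1′ of ring B, a phenol with its OH at C2′. Ring A at C5 and ring B at C3′ each carry the same C15 chain, a (6E)-3,7,11-trimethyldodeca-1,6,10-trien-3-yl group. It is attached through its C3, an acyclic all-carbon quaternary stereocentre bearing the arene, a methyl, a vinyl and the CH2 of a homogeranyl chain. The two stereocentres do not stand next to each other: two rings and the ether oxygen separate them, so neither can direct the other. They are of opposite sense (3R on ring A, 3S on ring B), so one chiral catalyst cannot set both in a single pass. At each centre the groups to be told apart are methyl, vinyl and a primary alkyl chain, with no heteroatom close enough to hold a reagent. Fragile groups are the catechol (air oxidation), the four trisubstituted alkenes in 1,5-relationship (acid-triggered cation–olefin cyclisation), the two vinyl groups and the diaryl ether (dissolving metals). The real difficulty is the pair of remote quaternary benzylic stereocentres, followed by the ether bond between two electron-rich, ortho-oxygenated rings. The key step exploits the fact that C3 of each side chain carries CH3 and CH=CH2 side by side on an aryl-bearing carbon. That pair is what addition of H and a vinyl group across the C1=C2 bond of a 2-aryl-1-alkene, ArC(=CH2)CH2R, leaves behind.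

## Logic of the disconnections

19 to 18: the three O–CH2 acetal bonds are cut. All phenols are masked as one kind of acetal that leaves without hydrogenation, strong Lewis acid or dissolving metal. Nothing is gained in the skeleton. The forward step must unmask a catechol and a phenol under acid mild enough to spare four trisubstituted alkenes.

18 to 11 and 17: the C1′(ring B)–O bond of the diaryl ether is cut. This divides the molecule into halves of nearly equal size (C25 and C23), each with one stereocentre, so the opposite configurations can be set independently with mirror-image catalysts. The forward step is a copper-catalysed C–O coupling between a phenol and an aryl bromide that each carry one ortho acetal, under base and heat only.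

11 to 8: the C–O bond at the future ether carbon of ring A is cut back to C–H. This oxygen lies ortho to an acetal oxygen at the only unhindered ortho site. Ring A can then come from a cheap 3,4-dioxygenated acetophenone, and no halogen is carried through the key step. The lithiation must choose the C–H next to the para oxygen over the one beside the quaternary carbon, and must leave the vinyl group alone.

8 to 6 and 7 (key): the bond between the quaternary C3 and its vinyl carbon is cut, together with one C–H bond of the C3 methyl group. In one sentence: each quaternary carbon is made by nickel-catalysed asymmetric hydrovinylation of a 2-aryl-1-alkene with 7. That sentence does not fit the usual route, which joins the arene to C3 of a farnesyl unit. The stereocentre and two of its four substituents vanish, leaving an achiral 1,1-disubstituted alkene and a C2 gas. The forward step must be Markovnikov, must select the Si face of the prochiral carbon, and must touch only the styrenic alkene.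

17 to 16 and 7: the same two bonds are cut on ring B. The gain is the same. The forward step needs the mirror-image catalyst (Re face), must tolerate the aryl bromide, and must cope with an ortho acetal next to the reacting alkene.

6 to 5 and 16 to 15: the C=CH2 bond is cut to a ketone. This turns the alkene into a carbonyl group that can be alkylated. The forward step is a methylenation of an enolisable aryl ketone.

5 to 2 and 3, and 15 to 13 and 3: the bond between the CH2 α to the carbonyl and the allylic CH2 is cut. The whole C10 terminus, with its (E)-alkene, arrives as one purchased piece. The forward step must be a mono-alkylation of a methyl ketone enolate at the primary carbon of 3.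

2 to 1 and 13 to 12: O–CH2 bonds are cut. Both starting acetophenones are commercial. The forward steps are simple phenol protections.

## Other disconnections considered

Alternative 1: this is the first disconnection that comes to mind. The cut is the aryl–C3 bond of each side chain, after the same ether disconnection. The forward key step is a copper-catalysed enantioselective SN2′ arylation of the C15 allylic phosphate A1 with an aryl–aluminium reagent. For ring B the reagent would come from mono bromine–lithium exchange of A2, and 17 would be reached in two operations from A2. It is admittedly shorter. The grounds for preferring the chosen plan are: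
- The copper catalyst must tell CH3 from CH2CH2R on an allyl terminus that carries no arene, whereas in step 4 the prochiral carbon is flanked by an arene and an alkyl chain.
- The configuration would depend on the 2E/2Z purity of A1, the 2Z isomer leading to the antipode. In the chosen route the geometry of 3 never touches the stereocentre.
- Attack at C1 of A1 would give the linear farnesyl arene as a constitutional isomer.
- Ring A would need an aryl–metal on a ring with three differentiated oxygens.

Alternative 2: the cuts are C3–C4 and C3–vinyl. The forward key step is lithiation of the secondary benzylic carbamate A3, borylation with the homogeranyl boronic ester A5 and stereospecific 1,2-metallate rearrangement to the tertiary boronic ester A4. Zweifel olefination would then give 8. Stereochemistry would be carried from an easily set carbinol centre, but the chosen plan is preferred on these grounds: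
- It costs four operations per centre (asymmetric reduction, carbamoylation, lithiation–borylation, olefination) plus the preparation of A5, against three.
- sec-Butyllithium cannot be used beside the aryl bromide needed on ring B.
- Electron-rich benzylic boronate complexes tend to revert, which erodes configuration.
- The iodine of the Zweifel step would meet two nucleophilic trisubstituted alkenes.

Alternative 3: the cut is the C3′(ring B)–C3 bond by a [3,3] shift. The forward key step is an aromatic Claisen rearrangement of the farnesyl ether A6, made enantioselective by a chiral boron Lewis acid chelated between the free OH and the ether oxygen. It would give A7 directly, and arylation of its less hindered OH would follow. The chosen plan is preferred on these grounds: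
- The rearrangement fits ring B only. On ring A the chain is meta to both flanking oxygens and para to the middle one, and a Claisen–Cope relay to a para position would deliver the linear farnesyl group.
- Two unrelated stereochemical solutions would therefore be needed.
- The asymmetric variant needs a stoichiometric chiral reagent and must distinguish CH3 from CH2R.
- The union would have to choose between the two OH groups of a free catechol under copper catalysis.

Key step: step 4

Assumption: commercial 3 is taken as the pure (2E) isomer. L is (Ra,Sc,Sc)-O,O′-(1,1′-binaphthalene-2,2′-diyl) N,N-bis(1-phenylethyl)phosphoramidite and ent-L is its mirror image. The sense of induction of L is assumed from the 2-aryl-1-butene model; if a test run shows the opposite sense, L and ent-L change places.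

## Route

Step 1
Reactants: 1 1-(3,4-dihydroxyphenyl)ethan-1-one
Product: 2 1-[3,4-bis(methoxymethoxy)phenyl]ethan-1-one
Conditions: MOMCl (2.6 equiv), iPr2NEt (3 equiv), CH2Cl2, 0 °C → rt
Reagents that add atoms: chloromethyl methyl ether, COCCl
Why: Williamson-type O-alkylation of both phenols (MOM protection); the acetals should survive every basic and organometallic step that follows, and they direct the ortho-lithiation of step 5.

Step 2
Reactants: 2 1-[3,4-bis(methoxymethoxy)phenyl]ethan-1-one; 3 geranyl bromide [(2E)-1-bromo-3,7-dimethylocta-2,6-diene]
Product: 5 (4E)-1-[3,4-bis(methoxymethoxy)phenyl]-5,9-dimethyldeca-4,8-dien-1-one, via lithium enolate 4 (not isolated)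
Conditions: LDA (1.05 equiv), THF, −78 °C; then 3 (1.0 equiv), DMPU, −78 → −20 °C
Reagents that add atoms: none
Why: Kinetic enolate formation at the methyl group and SN2 alkylation by the primary allylic bromide (enolate alkylation); attack at C1 of 3 keeps the (E)-alkene, and one equivalent of 3 at low temperature should limit dialkylation.

Step 3
Reactants: 5 (4E)-1-[3,4-bis(methoxymethoxy)phenyl]-5,9-dimethyldeca-4,8-dien-1-one
Product: 6 4-[(5E)-6,10-dimethylundeca-1,5,9-trien-2-yl]-1,2-bis(methoxymethoxy)benzene
Conditions: Ph3PCH3Br (1.5 equiv), KOtBu (1.45 equiv), THF, 0 °C → rt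
Reagents that add atoms: methyltriphenylphosphonium bromide, C[P+](c1ccccc1)(c1ccccc1)c1ccccc1.[Br-]
Why: Wittig methylenation of the aryl alkyl ketone with the non-stabilised ylide should give the 1,1-disubstituted styrene; no stereochemistry is at issue, and the remote alkenes and the acetals are inert to the ylide.

Step 4
Reactants: 6 4-[(5E)-6,10-dimethylundeca-1,5,9-trien-2-yl]-1,2-bis(methoxymethoxy)benzene; 7 ethylene
Product: 8 1,2-bis(methoxymethoxy)-4-[(3R,6E)-3,7,11-trimethyldodeca-1,6,10-trien-3-yl]benzene
Conditions: [(η3-C3H5)NiBr]2 (2.5 mol%), L (5 mol%), NaBArF4 (6 mol%), 7 (1 atm), CH2Cl2, −40 → 0 °C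
Reagents that add atoms: none
Why: Nickel-catalysed asymmetric hydrovinylation of an α-alkyl vinylarene, the reaction type established for 2-aryl-1-butenes. The allylnickel bromide dimer, L and NaBArF4 give under 7 a cationic L·Ni–H, which adds to C1=C2 of 6 in the Markovnikov sense, so that C1 becomes the methyl group and C2 a tertiary η3-benzyl nickel centre. Ethylene then inserts into the Ni–C2 bond, and β-hydride elimination from the new Ni–CH2CH2 unit releases the vinyl group and returns Ni–H; no ring is closed. The new stereocentre (C2 of 6, C3 of 8) is controlled by the catalyst alone: the phosphoramidite decides which face of the benzyl–nickel carbon meets ethylene, and delivery to the Si face of C2 (priorities aryl > CH2 chain > =CH2) gives 3R. The step needs chemoselectivity for the styrenic alkene, which the substrate secures because only this alkene can form a stabilised η3-benzyl species and the two trisubstituted alkenes cannot. The product vinyl group sits on a quaternary carbon, has no allylic hydrogen to isomerise and is hindered, and insertion of the C5=C6 alkene into the benzyl–nickel bond would need a cyclobutane or a 5-endo closure onto a fully substituted carbon. The competing path is isomerisation of 6 to the internal trisubstituted styrene by β-hydride elimination towards C3, which low temperature and the non-coordinating counter-ion should hold back. Both ortho positions of the arene are free, so the benzyl–nickel intermediate can lie coplanar with the ring as in the model substrates.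

Step 5
Reactants: 8 1,2-bis(methoxymethoxy)-4-[(3R,6E)-3,7,11-trimethyldodeca-1,6,10-trien-3-yl]benzene
Product: 11 2,3-bis(methoxymethoxy)-5-[(3R,6E)-3,7,11-trimethyldodeca-1,6,10-trien-3-yl]phenol, via aryllithium 9 (not isolated), via dimethyl arylboronate 10 (not isolated)
Conditions: n-BuLi (1.2 equiv), THF, −20 → 0 °C; B(OMe)3, −78 °C → rt; then 30% H2O2, aq NaOH, 0 °C
Reagents that add atoms: hydrogen peroxide, OO (oxygen of the new OH); trimethyl borate, COB(OC)OC (boron only in intermediate 10)
Why: Directed ortho-metalation, then borylation and oxidation of the C–B bond: the acetal on the oxygen para to the side chain directs lithium to its only unhindered ortho C–H, the other ortho site of the catechol unit being shielded by the quaternary carbon. The stereocentre has no acidic hydrogen and the unactivated alkenes should not react with n-BuLi or basic peroxide at these temperatures.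

Step 6
Reactants: 12 1-(3-bromo-2-hydroxyphenyl)ethan-1-one
Product: 13 1-[3-bromo-2-(methoxymethoxy)phenyl]ethan-1-one
Conditions: MOMCl (1.5 equiv), iPr2NEt (2 equiv), CH2Cl2, 0 → 40 °C
Reagents that add atoms: chloromethyl methyl ether, COCCl
Why: O-alkylation of the phenol with MOMCl (MOM protection); the small, very reactive electrophile should reach the hydrogen-bonded, doubly flanked phenol on gentle warming.

Step 7
Reactants: 13 1-[3-bromo-2-(methoxymethoxy)phenyl]ethan-1-one; 3 geranyl bromide
Product: 15 (4E)-1-[3-bromo-2-(methoxymethoxy)phenyl]-5,9-dimethyldeca-4,8-dien-1-one, via lithium enolate 14 (not isolated)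
Conditions: LDA (1.05 equiv), THF, −78 °C; then 3 (1.0 equiv), DMPU, −78 → −20 °C
Reagents that add atoms: none
Why: Enolate alkylation as in step 2; at −78 °C the amide base should deprotonate the methyl ketone much faster than it attacks the aryl bromide, so the halogen is kept for step 10.

Step 8
Reactants: 15 (4E)-1-[3-bromo-2-(methoxymethoxy)phenyl]-5,9-dimethyldeca-4,8-dien-1-one
Product: 16 1-bromo-3-[(5E)-6,10-dimethylundeca-1,5,9-trien-2-yl]-2-(methoxymethoxy)benzene
Conditions: Ph3PCH3Br (2 equiv), KOtBu (1.9 equiv), THF, 0 °C → 45 °C
Reagents that add atoms: methyltriphenylphosphonium bromide, C[P+](c1ccccc1)(c1ccccc1)c1ccccc1.[Br-]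
Why: Wittig methylenation as in step 3; the ortho acetal slows addition, so excess ylide and mild warming are planned, and the aryl bromide is inert to the ylide.

Step 9
Reactants: 16 1-bromo-3-[(5E)-6,10-dimethylundeca-1,5,9-trien-2-yl]-2-(methoxymethoxy)benzene; 7 ethylene
Product: 17 1-bromo-2-(methoxymethoxy)-3-[(3S,6E)-3,7,11-trimethyldodeca-1,6,10-trien-3-yl]benzene
Conditions: [(η3-C3H5)NiBr]2 (5 mol%), ent-L (10 mol%), NaBArF4 (12 mol%), 7 (1 atm), CH2Cl2, −20 °C → rt
Reagents that add atoms: none
Why: The same nickel-catalysed asymmetric hydrovinylation as in step 4, run with the mirror-image ligand so that ethylene meets the Re face of C2 and the 3S centre results. Aryl bromides are compatible with the cationic Ni(II) hydride cycle, and the ortho acetal is the main uncertainty, which is why loading and temperature are raised.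

Step 10
Reactants: 11 2,3-bis(methoxymethoxy)-5-[(3R,6E)-3,7,11-trimethyldodeca-1,6,10-trien-3-yl]phenol; 17 1-bromo-2-(methoxymethoxy)-3-[(3S,6E)-3,7,11-trimethyldodeca-1,6,10-trien-3-yl]benzene
Product: 18 1,2-bis(methoxymethoxy)-3-{2-(methoxymethoxy)-3-[(3S,6E)-3,7,11-trimethyldodeca-1,6,10-trien-3-yl]phenoxy}-5-[(3R,6E)-3,7,11-trimethyldodeca-1,6,10-trien-3-yl]benzene
Conditions: CuI (20 mol%), picolinic acid (40 mol%), K3PO4 (2 equiv), DMSO, 90 °C, Ar
Reagents that add atoms: none
Why: Ullmann-type Cu(I)-catalysed C–O coupling with a ligand system suited to ortho-substituted partners: the phenoxide of 11 binds copper, and oxidative addition of the aryl bromide followed by reductive elimination forms the ether. Both quaternary centres lack α-hydrogens and cannot epimerise, and acetals and alkenes should be stable to phosphate base at this temperature.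

Step 11
Reactants: 18 1,2-bis(methoxymethoxy)-3-{2-(methoxymethoxy)-3-[(3S,6E)-3,7,11-trimethyldodeca-1,6,10-trien-3-yl]phenoxy}-5-[(3R,6E)-3,7,11-trimethyldodeca-1,6,10-trien-3-yl]benzene
Product: 19 3-{2-hydroxy-3-[(3S,6E)-3,7,11-trimethyldodeca-1,6,10-trien-3-yl]phenoxy}-5-[(3R,6E)-3,7,11-trimethyldodeca-1,6,10-trien-3-yl]benzene-1,2-diol (CNP0325484.1)
Conditions: p-TsOH·H2O (0.3 equiv), degassed MeOH–THF, 40 °C, Ar
Reagents that add atoms: none
Why: Acid-catalysed transacetalisation of the three aryl MOM ethers to methanol (MOM cleavage) should release the catechol and the phenol; a catalytic sulfonic acid in methanol is mild enough for geranyl-type chains, and exclusion of air protects the catechol.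

## Compound list

1 | 1-(3,4-dihydroxyphenyl)ethan-1-one | CC(=O)c1ccc(O)c(O)c1 | starting material
2 | 1-[3,4-bis(methoxymethoxy)phenyl]ethan-1-one | CC(=O)c1ccc(OCOC)c(OCOC)c1 | intermediate
3 | geranyl bromide, (2E)-1-bromo-3,7-dimethylocta-2,6-diene | CC(C)=CCC/C(C)=C/CBr | starting material
4 | lithium 1-[3,4-bis(methoxymethoxy)phenyl]ethen-1-olate (not isolated) | C=C(O[Li])c1ccc(OCOC)c(OCOC)c1 | intermediate
5 | (4E)-1-[3,4-bis(methoxymethoxy)phenyl]-5,9-dimethyldeca-4,8-dien-1-one | O=C(CC/C=C(\C)CCC=C(C)C)c1ccc(OCOC)c(OCOC)c1 | intermediate
6 | 4-[(5E)-6,10-dimethylundeca-1,5,9-trien-2-yl]-1,2-bis(methoxymethoxy)benzene | C=C(CC/C=C(\C)CCC=C(C)C)c1ccc(OCOC)c(OCOC)c1 | intermediate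
7 | ethylene | C=C | starting material
8 | 1,2-bis(methoxymethoxy)-4-[(3R,6E)-3,7,11-trimethyldodeca-1,6,10-trien-3-yl]benzene | C=C[C@@](C)(CC/C=C(\C)CCC=C(C)C)c1ccc(OCOC)c(OCOC)c1 | intermediate
9 | {2,3-bis(methoxymethoxy)-5-[(3R,6E)-3,7,11-trimethyldodeca-1,6,10-trien-3-yl]phenyl}lithium (not isolated) | C=C[C@@](C)(CC/C=C(\C)CCC=C(C)C)c1cc([Li])c(OCOC)c(OCOC)c1 | intermediate
10 | dimethyl {2,3-bis(methoxymethoxy)-5-[(3R,6E)-3,7,11-trimethyldodeca-1,6,10-trien-3-yl]phenyl}boronate (not isolated) | C=C[C@@](C)(CC/C=C(\C)CCC=C(C)C)c1cc(B(OC)OC)c(OCOC)c(OCOC)c1 | intermediate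
11 | 2,3-bis(methoxymethoxy)-5-[(3R,6E)-3,7,11-trimethyldodeca-1,6,10-trien-3-yl]phenol | C=C[C@@](C)(CC/C=C(\C)CCC=C(C)C)c1cc(O)c(OCOC)c(OCOC)c1 | intermediate
12 | 1-(3-bromo-2-hydroxyphenyl)ethan-1-one | CC(=O)c1cccc(Br)c1O | starting material
13 | 1-[3-bromo-2-(methoxymethoxy)phenyl]ethan-1-one | CC(=O)c1cccc(Br)c1OCOC | intermediate
14 | lithium 1-[3-bromo-2-(methoxymethoxy)phenyl]ethen-1-olate (not isolated) | C=C(O[Li])c1cccc(Br)c1OCOC | intermediate
15 | (4E)-1-[3-bromo-2-(methoxymethoxy)phenyl]-5,9-dimethyldeca-4,8-dien-1-one | O=C(CC/C=C(\C)CCC=C(C)C)c1cccc(Br)c1OCOC | intermediate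
16 | 1-bromo-3-[(5E)-6,10-dimethylundeca-1,5,9-trien-2-yl]-2-(methoxymethoxy)benzene | C=C(CC/C=C(\C)CCC=C(C)C)c1cccc(Br)c1OCOC | intermediate
17 | 1-bromo-2-(methoxymethoxy)-3-[(3S,6E)-3,7,11-trimethyldodeca-1,6,10-trien-3-yl]benzene | C=C[C@](C)(CC/C=C(\C)CCC=C(C)C)c1cccc(Br)c1OCOC | intermediate
18 | 1,2-bis(methoxymethoxy)-3-{2-(methoxymethoxy)-3-[(3S,6E)-3,7,11-trimethyldodeca-1,6,10-trien-3-yl]phenoxy}-5-[(3R,6E)-3,7,11-trimethyldodeca-1,6,10-trien-3-yl]benzene | C=C[C@@](C)(CC/C=C(\C)CCC=C(C)C)c1cc(OCOC)c(OCOC)c(Oc2cccc([C@](C)(C=C)CC/C=C(\C)CCC=C(C)C)c2OCOC)c1 | intermediate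
19 | 3-{2-hydroxy-3-[(3S,6E)-3,7,11-trimethyldodeca-1,6,10-trien-3-yl]phenoxy}-5-[(3R,6E)-3,7,11-trimethyldodeca-1,6,10-trien-3-yl]benzene-1,2-diol | C=C[C@@](C)(CC/C=C(\C)CCC=C(C)C)c1cc(O)c(O)c(Oc2cccc([C@](C)(C=C)CC/C=C(\C)CCC=C(C)C)c2O)c1 | target

## Step count and least certain steps

Total step count: 11. Longest linear sequence: 7 (steps 1, 2, 3, 4, 5, 10, 11); the ring B branch (steps 6 to 9) joins at step 10.

Step 4 (key step). What may go wrong: isomerisation of the 1,1-disubstituted alkene to the internal styrene, which removes substrate from the cycle; slow turnover because the two neighbouring acetal oxygens bind the cationic nickel; and incomplete facial discrimination, since the face is chosen between a CH2 chain and the forming methyl group. Fallback from 5, returning at 8: a Horner–Wadsworth–Emmons reaction with triethyl phosphonoacetate (NaH, THF) would give the (2E)-enoate F1, with the geometric isomer removed by chromatography. DIBAL-H reduction would give the allylic alcohol F2, and diethyl chlorophosphate with DMAP would give the allylic diethyl phosphate F3. Copper-catalysed enantioselective SN2′ methylation of F3 (chiral NHC–Cu, Me3Al, THF, −15 °C) would then put the methyl group on the aryl-bearing carbon and give 8.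

Step 9. What may go wrong: the ortho acetal twists the arene out of conjugation with the alkene, which slows Ni–H addition and destabilises the η3-benzyl intermediate; the acetal oxygen may also chelate nickel; and adventitious Ni(0) could insert into the C–Br bond. Fallback from 15, returning at 17: the same three operations would give the (2E)-enoate F4, the allylic alcohol F5 and the allylic diethyl phosphate F6. Copper-catalysed SN2′ methylation of F6 with the catalyst of opposite handedness would give 17. In this approach the arene is already attached to the prochiral carbon, so no coplanar benzyl–metal species is required.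

Step 10. What may go wrong: slow oxidative addition at an electron-rich aryl bromide flanked by an acetal, with protodebromination and oxidation of the electron-rich phenol taking over at the temperature needed. Fallback from 17, returning at 18: bromine–lithium exchange (n-BuLi, THF, −78 °C) would give the aryllithium F7, which triisopropyl borate and aqueous NH4Cl would convert into the arylboronic acid F8. Chan–Lam coupling of F8 with 11 (Cu(OAc)2, pyridine, 4 Å MS, CH2Cl2, air, rt) would form the ether at room temperature through a Cu(II)/Cu(III) manifold.

Step 11. What may go wrong: protonation of a trisubstituted alkene during the slow loss of the third acetal, leading to methanol addition or cation–olefin cyclisation, and air oxidation of the freed catechol. Fallback from 18, returning at 19: TESOTf with 2,2′-bipyridyl (CH2Cl2, 0 °C) would exchange the three aryl MOM ethers for silyl ethers and give the tris(triethylsilyl) ether F9. Buffered fluoride (TBAF, AcOH, THF, 0 °C) would then release 19 without any free Brønsted acid.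

## Further compounds

F1 | step 4 | ethyl (2E,6E)-3-[3,4-bis(methoxymethoxy)phenyl]-7,11-dimethyldodeca-2,6,10-trienoate | CCOC(=O)/C=C(/c1ccc(OCOC)c(OCOC)c1)CC/C=C(\C)CCC=C(C)C
F2 | step 4 | (2E,6E)-3-[3,4-bis(methoxymethoxy)phenyl]-7,11-dimethyldodeca-2,6,10-trien-1-ol | OC/C=C(/c1ccc(OCOC)c(OCOC)c1)CC/C=C(\C)CCC=C(C)C
F3 | step 4 | (2E,6E)-3-[3,4-bis(methoxymethoxy)phenyl]-7,11-dimethyldodeca-2,6,10-trien-1-yl diethyl phosphate | CCOP(=O)(OCC)OC/C=C(/c1ccc(OCOC)c(OCOC)c1)CC/C=C(\C)CCC=C(C)C
F4 | step 9 | ethyl (2E,6E)-3-[3-bromo-2-(methoxymethoxy)phenyl]-7,11-dimethyldodeca-2,6,10-trienoate | CCOC(=O)/C=C(/c1cccc(Br)c1OCOC)CC/C=C(\C)CCC=C(C)C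
F5 | step 9 | (2E,6E)-3-[3-bromo-2-(methoxymethoxy)phenyl]-7,11-dimethyldodeca-2,6,10-trien-1-ol | OC/C=C(/c1cccc(Br)c1OCOC)CC/C=C(\C)CCC=C(C)C
F6 | step 9 | (2E,6E)-3-[3-bromo-2-(methoxymethoxy)phenyl]-7,11-dimethyldodeca-2,6,10-trien-1-yl diethyl phosphate | CCOP(=O)(OCC)OC/C=C(/c1cccc(Br)c1OCOC)CC/C=C(\C)CCC=C(C)C
F7 | step 10 | {2-(methoxymethoxy)-3-[(3S,6E)-3,7,11-trimethyldodeca-1,6,10-trien-3-yl]phenyl}lithium | [Li]c1cccc([C@](C)(C=C)CC/C=C(\C)CCC=C(C)C)c1OCOC
F8 | step 10 | {2-(methoxymethoxy)-3-[(3S,6E)-3,7,11-trimethyldodeca-1,6,10-trien-3-yl]phenyl}boronic acid | OB(O)c1cccc([C@](C)(C=C)CC/C=C(\C)CCC=C(C)C)c1OCOC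
F9 | step 11 | 1,2-bis(triethylsilyloxy)-3-{2-(triethylsilyloxy)-3-[(3S,6E)-3,7,11-trimethyldodeca-1,6,10-trien-3-yl]phenoxy}-5-[(3R,6E)-3,7,11-trimethyldodeca-1,6,10-trien-3-yl]benzene | C=C[C@@](C)(CC/C=C(\C)CCC=C(C)C)c1cc(O[Si](CC)(CC)CC)c(O[Si](CC)(CC)CC)c(Oc2cccc([C@](C)(C=C)CC/C=C(\C)CCC=C(C)C)c2O[Si](CC)(CC)CC)c1
A1 | alternative 1 | diethyl (2E,6E)-3,7,11-trimethyldodeca-2,6,10-trien-1-yl phosphate | CCOP(=O)(OCC)OC/C=C(\C)CC/C=C(\C)CCC=C(C)C
A2 | alternative 1 | 1,3-dibromo-2-(methoxymethoxy)benzene | COCOc1c(Br)cccc1Br
A3 | alternative 2 | (1R)-1-[3,4-bis(methoxymethoxy)phenyl]ethyl N,N-diisopropylcarbamate | C[C@@H](OC(=O)N(C(C)C)C(C)C)c1ccc(OCOC)c(OCOC)c1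
A4 | alternative 2 | 2-{(2R,5E)-2-[3,4-bis(methoxymethoxy)phenyl]-6,10-dimethylundeca-5,9-dien-2-yl}-4,4,5,5-tetramethyl-1,3,2-dioxaborolane | CC1(C)OB(OC1(C)C)[C@@](C)(CC/C=C(\C)CCC=C(C)C)c1ccc(OCOC)c(OCOC)c1
A5 | alternative 2 | 2-[(3E)-4,8-dimethylnona-3,7-dien-1-yl]-4,4,5,5-tetramethyl-1,3,2-dioxaborolane | CC(C)=CCC/C(C)=C/CCB1OC(C)(C)C(C)(C)O1
A6 | alternative 3 | 2-{[(2E,6E)-3,7,11-trimethyldodeca-2,6,10-trien-1-yl]oxy}phenol | Oc1ccccc1OC/C=C(\C)CC/C=C(\C)CCC=C(C)C
A7 | alternative 3 | 3-[(3S,6E)-3,7,11-trimethyldodeca-1,6,10-trien-3-yl]benzene-1,2-diol | C=C[C@](C)(CC/C=C(\C)CCC=C(C)C)c1cccc(O)c1O
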